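**Retrosynthetic overview**
1. Target enone 23 ⇐ β-silyloxy ketone 22 by loss of silanol; the C1 oxygen is a traceless control element.
2. 22 ⇐ acyclic coumarinyl ether 18 by one radical bicyclisation that forms C4–C5 (ring A) and then C10–C9 (ring B); an allylic sulfone leaves as a radical to fix the Δ7 alkene, and the Z-alkene puts CH2OAr axial.
3. 18 ⇐ enal 14 + silyl dienol ether 16 by a catalytic asymmetric aldol, the only step that uses a chiral reagent.
4. 14 ⇐ cross-metathesis (methacrolein) of sulfone 12 ⇐ Z-diol 9 (3-methylbutenolide + allylmagnesium bromide), two Mitsunobu reactions and S-oxidation.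
5. Isofraxidin 5 ⇐ resorcinol by formylation, dibromination, Cu-methoxylation and Wittig lactonisation.

Assumption: terpenoid carbons carry drimane numbers (C1–C10, C11 = OCH2, C12 = 8-Me; target = 5S,9S,10R), and the (R,R)-bisphosphoramide/SiCl4 aldol is taken to attack the Re face of the enal (the (S,S)-catalyst is used if the sense is opposite).

**Step 1**
Reactants: 1 resorcinol
Product: 2 2,4-dihydroxybenzaldehyde
Conditions: POCl3, DMF, MeCN, −15 °C → rt; then H2O, 50 °C
Reagents that add atoms: N,N-dimethylformamide CN(C)C=O; water O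
Why: Vilsmeier–Haack formylation goes to C4 of resorcinol, the unhindered position para to one OH and ortho to the other.

**Step 2**
Reactants: 2 2,4-dihydroxybenzaldehyde
Product: 3 3,5-dibromo-2,4-dihydroxybenzaldehyde
Conditions: Br2 (2.1 equiv), AcOH, rt
Reagents that add atoms: bromine BrBr
Why: Electrophilic aromatic bromination fills the two positions ortho/para to both hydroxyls (C3, C5); C6 is meta to both and stays free.

**Step 3**
Reactants: 3 3,5-dibromo-2,4-dihydroxybenzaldehyde
Product: 4 2,4-dihydroxy-3,5-dimethoxybenzaldehyde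
Conditions: NaOMe (6 equiv), CuCl (0.3 equiv), DMF/MeOH, 110 °C; then aq. HCl
Reagents that add atoms: sodium methoxide C[O-].[Na+]
Why: Copper-catalysed Ullmann-type methoxylation of ortho-bromophenoxides (the dibromo-hydroxybenzaldehyde → syringaldehyde reaction type) replaces both bromides and leaves aldehyde and phenols unchanged.

**Step 4**
Reactants: 4 2,4-dihydroxy-3,5-dimethoxybenzaldehyde
Product: 5 isofraxidin (7-hydroxy-6,8-dimethoxy-2H-chromen-2-one)
Conditions: Ph3P=CHCO2Et (1.2 equiv), N,N-diethylaniline, reflux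
Reagents that add atoms: ethyl (triphenylphosphoranylidene)acetate CCOC(=O)C=P(c1ccccc1)(c1ccccc1)c1ccccc1
Why: Wittig olefination of the salicylaldehyde followed by thermal E→Z isomerisation and lactonisation onto the 2-OH gives the coumarin; the OH flanked by two methoxy groups remains as the free 7-OH.

**Step 5**
Reactants: 6 3-methylfuran-2(5H)-one; 7 allylmagnesium bromide
Product: 9 (2Z)-3-methylhepta-2,6-diene-1,4-diol (racemic), via lactol 8 (not isolated)
Conditions: DIBAL-H (1.05 equiv), CH2Cl2, −78 °C; then 7 (3 equiv), Et2O, −78 → 0 °C; Rochelle salt work-up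
Reagents that add atoms: none
Why: DIBAL 1,2-reduction stops at the lactol (as its aluminium alkoxide), whose open Z-hydroxy-enal form adds the allyl Grignard 1,2; the butenolide ring fixes the Z geometry of the future C8=C9 bond, and the new carbinol (C7) is racemic and later destroyed.

**Step 6**
Reactants: 9 (2Z)-3-methylhepta-2,6-diene-1,4-diol; 5 isofraxidin
Product: 10 7-{[(2Z)-4-hydroxy-3-methylhepta-2,6-dien-1-yl]oxy}-6,8-dimethoxy-2H-chromen-2-one
Conditions: PPh3, DIAD, THF, 0 °C → rt (9 in slight excess)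
Reagents that add atoms: none
Why: Mitsunobu etherification activates the primary allylic hydroxyl selectively, and the acidic phenol (pKa about 8) attacks by SN2 faster than the secondary hydroxyl can close a dihydrofuran; the neutral conditions spare the lactone.

**Step 7**
Reactants: 10 7-{[(2Z)-4-hydroxy-3-methylhepta-2,6-dien-1-yl]oxy}-6,8-dimethoxy-2H-chromen-2-one
Product: 11 6,8-dimethoxy-7-{[(2Z)-3-methyl-4-(phenylsulfanyl)hepta-2,6-dien-1-yl]oxy}-2H-chromen-2-one
Conditions: PhSH (1.5 equiv), PPh3, DIAD, toluene, 0 °C → rt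
Reagents that add atoms: thiophenol Sc1ccccc1
Why: Mitsunobu thioetherification (SN2) of the secondary allylic alcohol puts sulfur on C7 without ionising the Z-allyl system and without base, which would cause 1,4-elimination of the aryloxide; the configuration at C7 is irrelevant.

**Step 8**
Reactants: 11 6,8-dimethoxy-7-{[(2Z)-3-methyl-4-(phenylsulfanyl)hepta-2,6-dien-1-yl]oxy}-2H-chromen-2-one
Product: 12 6,8-dimethoxy-7-{[(2Z)-3-methyl-4-(phenylsulfonyl)hepta-2,6-dien-1-yl]oxy}-2H-chromen-2-one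
Conditions: (NH4)6Mo7O24·4H2O (10 mol%), 30% H2O2 (4 equiv), EtOH, 0 °C → rt
Reagents that add atoms: hydrogen peroxide OO
Why: Molybdate/peroxide oxidation takes the sulfide through the sulfoxide to the sulfone chemoselectively in the presence of alkenes, as in Julia olefination sequences.

**Step 9**
Reactants: 12 6,8-dimethoxy-7-{[(2Z)-3-methyl-4-(phenylsulfonyl)hepta-2,6-dien-1-yl]oxy}-2H-chromen-2-one; 13 methacrolein
Product: 14 (2E,6Z)-8-[(6,8-dimethoxy-2-oxo-2H-chromen-7-yl)oxy]-2,6-dimethyl-5-(phenylsulfonyl)octa-2,6-dienal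
Conditions: Hoveyda–Grubbs II (5 mol%), 13 (10 equiv), CH2Cl2, 40 °C
Reagents that add atoms: none
Why: Olefin cross-metathesis of the only terminal alkene with methacrolein gives the E-configured 2-methyl-2-enal (future C5=C10) under thermodynamic control; the trisubstituted allyl sulfone alkene and the coumarin double bond do not react.

**Step 10**
Reactants: 15 3-methylbut-3-en-2-one
Product: 16 trimethyl[(3-methylbuta-1,3-dien-2-yl)oxy]silane
Conditions: TMSOTf, Et3N, Et2O, 0 °C
Reagents that add atoms: trimethylsilyl trifluoromethanesulfonate C[Si](C)(C)OS(=O)(=O)C(F)(F)F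
Why: Soft enolisation and O-silylation can only take place at the methyl group, giving the 2-silyloxydiene for a Mukaiyama aldol.

**Step 11**
Reactants: 14 (2E,6Z)-8-[(6,8-dimethoxy-2-oxo-2H-chromen-7-yl)oxy]-2,6-dimethyl-5-(phenylsulfonyl)octa-2,6-dienal; 16 trimethyl[(3-methylbuta-1,3-dien-2-yl)oxy]silane
Product: 17 7-{[(2Z,6E,8R)-8-hydroxy-3,7,11-trimethyl-10-oxo-4-(phenylsulfonyl)dodeca-2,6,11-trien-1-yl]oxy}-6,8-dimethoxy-2H-chromen-2-one (1:1 at the sulfone carbon)
Conditions: SiCl4 (1.5 equiv), Denmark (R,R)-bisphosphoramide (5 mol%), i-Pr2NEt (0.2 equiv), CH2Cl2, −78 °C; aq. KF/NaHCO3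
Reagents that add atoms: none
Why: Lewis-base-activated SiCl4 Mukaiyama aldol of a methyl ketone enolsilane with a conjugated aldehyde; the chiral phosphoramide–silyl cation directs Re-face attack and sets the R carbinol (C1) regardless of the remote racemic sulfone centre, under non-basic conditions.

**Step 12**
Reactants: 17 7-{[(2Z,6E,8R)-8-hydroxy-3,7,11-trimethyl-10-oxo-4-(phenylsulfonyl)dodeca-2,6,11-trien-1-yl]oxy}-6,8-dimethoxy-2H-chromen-2-one
Product: 18 7-{[(2Z,6E,8R)-8-(tert-butyldimethylsilyloxy)-3,7,11-trimethyl-10-oxo-4-(phenylsulfonyl)dodeca-2,6,11-trien-1-yl]oxy}-6,8-dimethoxy-2H-chromen-2-one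
Conditions: TBSOTf (1.3 equiv), 2,6-lutidine, CH2Cl2, −78 °C
Reagents that add atoms: tert-butyldimethylsilyl trifluoromethanesulfonate CC(C)(C)[Si](C)(C)OS(=O)(=O)C(F)(F)F
Why: Silylation blocks retro-aldol, oxa-Michael and β-elimination of the β-hydroxy enone and makes the C1 substituent large enough to steer the cyclisation; no stereocentre is touched.

**Step 13**
Reactants: 18 7-{[(2Z,6E,8R)-8-(tert-butyldimethylsilyloxy)-3,7,11-trimethyl-10-oxo-4-(phenylsulfonyl)dodeca-2,6,11-trien-1-yl]oxy}-6,8-dimethoxy-2H-chromen-2-one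
Product: 22 7-{[(1S,4aS,8R,8aR)-8-(tert-butyldimethylsilyloxy)-2,5,5,8a-tetramethyl-6-oxo-1,4,4a,5,6,7,8,8a-octahydronaphthalen-1-yl]methoxy}-6,8-dimethoxy-2H-chromen-2-one, via α-keto radical 19 (not isolated), via monocyclic radical 20 (not isolated), via β-sulfonyl radical 21 (not isolated)
Conditions: Fe(acac)3 (0.3 equiv), PhSiH3 (2.5 equiv, slow addition), EtOH/ethylene glycol 5:1, 0.01 M, 60 °C, degassed
Reagents that add atoms: none
Why: Proposed new method: Fe–H hydrogen-atom transfer to the isopropenyl ketone (closest known types: Fe(acac)3/silane MHAT olefin couplings and HAT-initiated polyene cyclisations, Mn(III) α-keto-radical polyene cyclisations, allyl sulfones as radical allyl-transfer acceptors) gives α-keto radical 19, which closes 6-endo onto C5 of the E-alkene through a chair with the OTBS group pseudo-axial (A1,2 strain with the C10 methyl) so that H5 ends cis to it (5S); radical 20 then closes through a chair onto C9 of the Z-allyl sulfone cis to H5 (10R) with CH2OAr axial (9S), and radical 21 expels PhSO2•, which fixes the Δ7 alkene and re-oxidises Fe(II), both sulfone epimers converging on 22.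

**Step 14**
Reactants: 22 7-{[(1S,4aS,8R,8aR)-8-(tert-butyldimethylsilyloxy)-2,5,5,8a-tetramethyl-6-oxo-1,4,4a,5,6,7,8,8a-octahydronaphthalen-1-yl]methoxy}-6,8-dimethoxy-2H-chromen-2-one
Product: 23 7-{[(1S,4aS,8aR)-2,5,5,8a-tetramethyl-6-oxo-1,4,4a,5,6,8a-hexahydronaphthalen-1-yl]methoxy}-6,8-dimethoxy-2H-chromen-2-one (target)
Conditions: p-TsOH·H2O (0.2 equiv), wet CH2Cl2, 40 °C
Reagents that add atoms: none
Why: Acid-mediated desilylation and β-elimination (axial C1–O anti to axial C2–H) of the β-silyloxy ketone gives the conjugated enone and erases the auxiliary C1 stereocentre while 5S, 9S and 10R are untouched.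

**Compound list**
1 | resorcinol | Oc1cccc(O)c1 | starting material
2 | 2,4-dihydroxybenzaldehyde | O=Cc1ccc(O)cc1O | intermediate
3 | 3,5-dibromo-2,4-dihydroxybenzaldehyde | O=Cc1cc(Br)c(O)c(Br)c1O | intermediate
4 | 2,4-dihydroxy-3,5-dimethoxybenzaldehyde | O=Cc1cc(OC)c(O)c(OC)c1O | intermediate
5 | isofraxidin | COc1cc2ccc(=O)oc2c(OC)c1O | intermediate
6 | 3-methylfuran-2(5H)-one | CC1=CCOC1=O | starting material
7 | allylmagnesium bromide | C=CC[Mg]Br | starting material
8 | 3-methyl-2,5-dihydrofuran-2-ol (lactol, present as aluminium alkoxide) | CC1=CCOC1O | intermediate (not isolated)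
9 | (2Z)-3-methylhepta-2,6-diene-1,4-diol (racemic) | OC/C=C(C)\C(O)CC=C | intermediate
10 | 7-{[(2Z)-4-hydroxy-3-methylhepta-2,6-dien-1-yl]oxy}-6,8-dimethoxy-2H-chromen-2-one | COc1cc2ccc(=O)oc2c(OC)c1OC/C=C(C)\C(O)CC=C | intermediate
11 | 6,8-dimethoxy-7-{[(2Z)-3-methyl-4-(phenylsulfanyl)hepta-2,6-dien-1-yl]oxy}-2H-chromen-2-one | COc1cc2ccc(=O)oc2c(OC)c1OC/C=C(C)\C(Sc1ccccc1)CC=C | intermediate
12 | 6,8-dimethoxy-7-{[(2Z)-3-methyl-4-(phenylsulfonyl)hepta-2,6-dien-1-yl]oxy}-2H-chromen-2-one | COc1cc2ccc(=O)oc2c(OC)c1OC/C=C(C)\C(CC=C)S(=O)(=O)c1ccccc1 | intermediate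
13 | methacrolein | CC(=C)C=O | starting material
14 | (2E,6Z)-8-[(6,8-dimethoxy-2-oxo-2H-chromen-7-yl)oxy]-2,6-dimethyl-5-(phenylsulfonyl)octa-2,6-dienal | COc1cc2ccc(=O)oc2c(OC)c1OC/C=C(C)\C(C/C=C(\C)C=O)S(=O)(=O)c1ccccc1 | intermediate
15 | 3-methylbut-3-en-2-one | CC(=O)C(C)=C | starting material
16 | trimethyl[(3-methylbuta-1,3-dien-2-yl)oxy]silane | C=C(O[Si](C)(C)C)C(C)=C | intermediate
17 | 7-{[(2Z,6E,8R)-8-hydroxy-3,7,11-trimethyl-10-oxo-4-(phenylsulfonyl)dodeca-2,6,11-trien-1-yl]oxy}-6,8-dimethoxy-2H-chromen-2-one | COc1cc2ccc(=O)oc2c(OC)c1OC/C=C(C)\C(C/C=C(\C)[C@H](O)CC(=O)C(C)=C)S(=O)(=O)c1ccccc1 | intermediate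
18 | 7-{[(2Z,6E,8R)-8-(tert-butyldimethylsilyloxy)-3,7,11-trimethyl-10-oxo-4-(phenylsulfonyl)dodeca-2,6,11-trien-1-yl]oxy}-6,8-dimethoxy-2H-chromen-2-one | COc1cc2ccc(=O)oc2c(OC)c1OC/C=C(C)\C(C/C=C(\C)[C@H](O[Si](C)(C)C(C)(C)C)CC(=O)C(C)=C)S(=O)(=O)c1ccccc1 | intermediate
19 | tertiary α-keto radical (C4 radical formed from 18 by H-atom addition) | COc1cc2ccc(=O)oc2c(OC)c1OC/C=C(C)\C(C/C=C(\C)[C@H](O[Si](C)(C)C(C)(C)C)CC(=O)[C](C)C)S(=O)(=O)c1ccccc1 | intermediate (not isolated)
20 | monocyclic tertiary radical (ring A closed, radical at C10) | COc1cc2ccc(=O)oc2c(OC)c1OC/C=C(C)\C(C[C@H]1[C](C)[C@H](O[Si](C)(C)C(C)(C)C)CC(=O)C1(C)C)S(=O)(=O)c1ccccc1 | intermediate (not isolated)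
21 | bicyclic β-sulfonyl radical (radical at C8) | COc1cc2ccc(=O)oc2c(OC)c1OC[C@H]1[C](C)C(S(=O)(=O)c3ccccc3)C[C@@H]2C(C)(C)C(=O)C[C@@H](O[Si](C)(C)C(C)(C)C)[C@]21C | intermediate (not isolated)
22 | 7-{[(1S,4aS,8R,8aR)-8-(tert-butyldimethylsilyloxy)-2,5,5,8a-tetramethyl-6-oxo-1,4,4a,5,6,7,8,8a-octahydronaphthalen-1-yl]methoxy}-6,8-dimethoxy-2H-chromen-2-one | COc1cc2ccc(=O)oc2c(OC)c1OC[C@H]1C(C)=CC[C@@H]2C(C)(C)C(=O)C[C@@H](O[Si](C)(C)C(C)(C)C)[C@]21C | intermediate
23 | 7-{[(1S,4aS,8aR)-2,5,5,8a-tetramethyl-6-oxo-1,4,4a,5,6,8a-hexahydronaphthalen-1-yl]methoxy}-6,8-dimethoxy-2H-chromen-2-one | COc1cc2ccc(=O)oc2c(OC)c1OC[C@H]1C(C)=CC[C@@H]2C(C)(C)C(=O)C=C[C@]21C | target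

**Totals**
Total step count: 14. Longest linear sequence: 12 steps (1 → 5, then steps 6–9 and 11–14 to 23).

**Three steps most likely to fail**

Step 13. The α-keto radical may be reduced before it cyclises, or the stereo-relay from C1 may be weak. The fallback separates radical generation from hydrogen-atom transfer. It sets out from 18: conjugate reduction with L-Selectride (THF, −78 °C) and trapping of the enolate with NBS gives the tertiary α-bromo ketone F1. Bromine abstraction from F1 with hexabutylditin under irradiation (benzene, 80 °C) starts the same cascade, with PhSO2• carried on by the ditin. The route is rejoined at 22.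

Step 6. The Z-1,4-diol may cyclodehydrate to a dihydrofuran under Mitsunobu activation. The fallback sets out from 9: SOCl2/Et3N (CH2Cl2, 0 °C) gives the cyclic sulfite F2. The potassium salt of 5 (K2CO3, DMF, 60 °C) opens it by SN2 at the primary allylic carbon, and acidic hydrolysis of the sulfite monoester returns to 10.

Step 7. SN2' attack or elimination may compete at the hindered secondary allylic carbinol. The fallback sets out from 10: MsCl/Et3N (CH2Cl2, −30 °C) gives the allylic mesylate F3, which is treated without isolation with PhSO2Na/Bu4NI in DMF. S-alkylation of the sulfinate gives the sulfone directly, so the route is rejoined at 12 without 11 and without step 8.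

**Further compounds**
F1 | step 13 | tertiary α-bromo ketone: 7-{[(2Z,6E,8R)-11-bromo-8-(tert-butyldimethylsilyloxy)-3,7,11-trimethyl-10-oxo-4-(phenylsulfonyl)dodeca-2,6-dien-1-yl]oxy}-6,8-dimethoxy-2H-chromen-2-one | COc1cc2ccc(=O)oc2c(OC)c1OC/C=C(C)\C(C/C=C(\C)[C@H](O[Si](C)(C)C(C)(C)C)CC(=O)C(C)(C)Br)S(=O)(=O)c1ccccc1
F2 | step 6 | cyclic sulfite: 4-allyl-5-methyl-4,7-dihydro-1,3,2-dioxathiepine 2-oxide | C=CCC1OS(=O)OCC=C1C
F3 | step 7 | allylic mesylate: (2Z)-1-[(6,8-dimethoxy-2-oxo-2H-chromen-7-yl)oxy]-3-methylhepta-2,6-dien-4-yl methanesulfonate | COc1cc2ccc(=O)oc2c(OC)c1OC/C=C(C)\C(OS(C)(=O)=O)CC=C
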